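**Strategy.** Ring A of the target (C1–C5, C10; ent-kaurane-type locants) with its C3–O–C6 ether is a β-alkoxy ketone. Retro-oxa-Michael opening gives a 4,4-dimethylcyclohex-2-enone whose C6–C5–C4(Me2)–C3=C2 array is a Claisen retron. The route rests on the C4–C5 disconnection: an Ireland–Claisen ring contraction of the silyl ketene acetal of an (S)-6-(2-methylprop-1-enyl) δ-lactone closes ring A, creates the gem-dimethyl quaternary carbon C4 and transfers chirality from the lactone carbinol to C5 in one operation. The derived oxa-cage then directs a Knoevenagel/Diels–Alder construction of the spiro-lactone and ring C, and a carbonyl-ene reaction closes ring D.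

Key step: step 3

Remark on locants: C1 ketone carbon, C2 CH2, C3 CH–O, C4 CMe2, C5 CH, C6 CH2O, C10 spiro carbon, C20 lactone CH2, C7 lactone C=O, C8 and C13 bridgeheads, C9 ring-fusion CH, C11/C12 CH2, C14 one-carbon bridge, C15 bridge ketone, C16 carbinol carbon, C17 its methyl.

Assumption: the configuration is taken exactly as written in the target SMILES (C6 trans to C20 on ring A, lactone and ring C cis-fused, 16-OH on the side of the C11–C12 bridge). Compounds 1, 2, 11, 13, 15 and 21 are taken as commercial.

Step 1
Reactants: 1 methyl 5-chloro-5-oxopentanoate; 2 (2-methylprop-1-en-1-yl)magnesium bromide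
Product: 3 methyl 7-methyl-5-oxooct-6-enoate
Conditions: Fe(acac)3 (3 mol%), THF, −78 °C
Reagents that add atoms: none
Why: Iron-catalysed acyl cross-coupling of the alkenyl Grignard reagent with the acid chloride is far faster at −78 °C than addition to the methyl ester or to the β,β-disubstituted enone that forms, and no stereocentre is involved.

Step 2
Reactants: 3 methyl 7-methyl-5-oxooct-6-enoate
Product: 5 (S)-6-(2-methylprop-1-en-1-yl)tetrahydro-2H-pyran-2-one, via hydroxy ester 4 (not isolated)
Conditions: (R)-2-methyl-CBS-oxazaborolidine (10 mol%), catecholborane, toluene, −78 °C; aqueous NaOH work-up; then Ti(OiPr)4 (5 mol%), toluene, 90 °C (−MeOH)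
Reagents that add atoms: none
Why: Corey–Bakshi–Shibata reduction, in which the (R)-oxazaborolidine treats the alkenyl group as the large substituent, should set the (S)-carbinol centre, and the mild Ti(OiPr)4-catalysed transesterification then closes the six-membered lactone without ionising the allylic C–O bond.

Step 3
Reactants: 5 (S)-6-(2-methylprop-1-en-1-yl)tetrahydro-2H-pyran-2-one
Product: 8 (R)-(6,6-dimethylcyclohex-3-en-1-yl)methanol, via silyl ketene acetal 6 (not isolated), via silyl ester 7 (not isolated)
Conditions: LDA, THF, −78 °C, then TMSCl; solvent exchange to toluene, 110 °C; then LiAlH4, THF, 0 °C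
Reagents that add atoms: none
Why: LDA/TMSCl converts the lactone into its cyclic silyl ketene acetal 6, whose C=C(OSi)–O–CH–CH=CMe2 unit is an allyl vinyl ether, and heating triggers a concerted [3,3]-sigmatropic shift in which the enolate α-carbon (future C5) bonds to the dimethyl-substituted alkene terminus (future C4) while the ring C–O bond breaks and the silyl ester C=O forms. The closest known reaction type is the Ireland–Claisen ring contraction of alkenyl lactones to cycloalkene carboxylic acids. The cyclohexene (ring A) is closed by this suprafacial [3,3] shift through the boat-like transition state imposed by the six-membered ketene acetal, that is, a pericyclic contraction of the oxacycle into the carbocycle and not an exo or endo attack. The single new stereocentre C5 is controlled by the (S)-carbinol carbon of the lactone: the alkenyl arm can reach the α-carbon only on the ring face it occupies, so chirality should be transferred fully to give the (R)-acid derivative, while C4 becomes the non-stereogenic gem-dimethyl quaternary carbon. The step needs O-silylation at the α-CH2 (the only acidic site) and rearrangement in preference to loss of the allylic carboxylate; low-temperature trapping, the intramolecular geometry and the C=O gained should secure this even though a quaternary carbon is formed. LiAlH4 then reduces the silyl ester 7 in the same flask to the primary alcohol.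

Step 4
Reactants: 8 (R)-(6,6-dimethylcyclohex-3-en-1-yl)methanol
Product: 9 (R)-tert-butyl[(6,6-dimethylcyclohex-3-en-1-yl)methoxy]dimethylsilane
Conditions: TBSCl, imidazole, CH2Cl2, rt
Reagents that add atoms: tert-butyldimethylsilyl chloride, CC(C)(C)[Si](C)(C)Cl
Why: Standard silylation of the primary alcohol masks the oxygen that later becomes the ether bridge while enolate chemistry is done next to the ketone; the stereocentre is untouched.

Step 5
Reactants: 9 (R)-tert-butyl[(6,6-dimethylcyclohex-3-en-1-yl)methoxy]dimethylsilane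
Product: 10 (R)-5-{[(tert-butyldimethylsilyl)oxy]methyl}-4,4-dimethylcyclohex-2-en-1-one
Conditions: dirhodium tetrakis(caprolactamate) Rh2(cap)4 (1 mol%), t-BuOOH (70% aq.), K2CO3, CH2Cl2, rt
Reagents that add atoms: tert-butyl hydroperoxide, CC(C)(C)OO
Why: Dirhodium-catalysed allylic C–H oxidation with TBHP can only abstract hydrogen from the single allylic CH2 (the other allylic carbon is quaternary) and should oxygenate the unhindered end of the allyl radical, giving the enone whose C=C lies next to the gem-dimethyl carbon.

Step 6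
Reactants: 10 (R)-5-{[(tert-butyldimethylsilyl)oxy]methyl}-4,4-dimethylcyclohex-2-en-1-one; 11 bromoethene (vinyl bromide)
Product: 12 (5R,6R)-5-{[(tert-butyldimethylsilyl)oxy]methyl}-4,4-dimethyl-6-vinylcyclohex-2-en-1-one
Conditions: LiHMDS, Pd2(dba)3 (2.5 mol%), P(t-Bu)3·HBF4 (10 mol%), THF/toluene, 0 °C to rt
Reagents that add atoms: none
Why: Palladium-catalysed α-alkenylation of a ketone enolate: the enone can be deprotonated only at its α' CH2 (the other α-carbon is vinylic and the γ-carbon quaternary), the vinyl group should settle trans to the silyloxymethyl arm, and this epimerisable centre is erased in the next step anyway.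

Step 7
Reactants: 12 (5R,6R)-5-{[(tert-butyldimethylsilyl)oxy]methyl}-4,4-dimethyl-6-vinylcyclohex-2-en-1-one; 13 formaldehyde (gas, from cracking paraformaldehyde)
Product: 14 (5S,6S)-5-{[(tert-butyldimethylsilyl)oxy]methyl}-6-(hydroxymethyl)-4,4-dimethyl-6-vinylcyclohex-2-en-1-one
Conditions: LDA, THF, −78 °C; CH2O (g), −78 °C; H2O quench
Reagents that add atoms: none
Why: LDA gives the extended enolate of the α-vinyl ketone, which undergoes aldol addition to formaldehyde at its α-carbon to create the quaternary centre, the electrophile approaching anti to the adjacent silyloxymethyl arm (1,2-induction, arm pseudo-axial to avoid allylic strain) so that CH2OH (C20) should end trans to it and the vinyl group (C9) cis.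

Step 8
Reactants: 14 (5S,6S)-5-{[(tert-butyldimethylsilyl)oxy]methyl}-6-(hydroxymethyl)-4,4-dimethyl-6-vinylcyclohex-2-en-1-one; 15 methyl 4,4-dimethoxy-3-oxopentanoate
Product: 16 [(1S,6S)-6-{[(tert-butyldimethylsilyl)oxy]methyl}-5,5-dimethyl-2-oxo-1-vinylcyclohex-3-en-1-yl]methyl 4,4-dimethoxy-3-oxopentanoate
Conditions: DMAP (0.2 equiv), toluene, 110 °C, 4 Å molecular sieves (−MeOH)
Reagents that add atoms: none
Why: DMAP-catalysed transesterification of a β-keto ester (through an acylketene or acylpyridinium) is driven by removal of methanol and acylates the only free hydroxyl; no stereocentre changes.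

Step 9
Reactants: 16 [(1S,6S)-6-{[(tert-butyldimethylsilyl)oxy]methyl}-5,5-dimethyl-2-oxo-1-vinylcyclohex-3-en-1-yl]methyl 4,4-dimethoxy-3-oxopentanoate
Product: 18 [(1S,2S,5S)-8,8-dimethyl-3-oxo-2-vinyl-6-oxabicyclo[3.2.1]octan-2-yl]methyl 4,4-dimethoxy-3-oxopentanoate, via hydroxy enone 17 (not isolated)
Conditions: HF·pyridine, THF, 0 °C to rt; then DBU (0.2 equiv), CH2Cl2, rt
Reagents that add atoms: none
Why: Fluoride cleaves the silyl ether, and base-catalysed intramolecular oxa-Michael addition (5-exo-trig) of the freed primary alcohol to the enone β-carbon closes the tetrahydrofuran, the oxygen being deliverable only to the ring face that carries the CH2OH arm, which fixes the new C3 stereocentre.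

Step 10
Reactants: 18 [(1S,2S,5S)-8,8-dimethyl-3-oxo-2-vinyl-6-oxabicyclo[3.2.1]octan-2-yl]methyl 4,4-dimethoxy-3-oxopentanoate
Product: 20 spiro alkylidene lactone (3-(2,2-dimethoxypropanoyl)-5,6-dihydro-2H-pyran-2-one whose C5 is C2 of the (1S,5S)-8,8-dimethyl-6-oxabicyclo[3.2.1]octan-3-one cage; lactone CH2 anti to the CH2O bridge), via keto aldehyde 19 (not isolated)
Conditions: OsO4 (2 mol%), NaIO4, 2,6-lutidine, dioxane/H2O 3:1, rt; then piperidinium acetate (20 mol%), CH2Cl2, 4 Å molecular sieves, rt
Reagents that add atoms: none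
Why: Lemieux–Johnson cleavage of the only C=C unmasks the neopentyl aldehyde, and intramolecular Knoevenagel condensation with the β-keto ester methylene closes the six-membered unsaturated lactone.

Step 11
Reactants: 20 spiro alkylidene lactone; 21 buta-1,3-diene
Product: 22 Diels–Alder adduct (cis-fused 8a-(2,2-dimethoxypropanoyl)-4a,5,8,8a-tetrahydroisochroman-1-one spiro-linked at its C4 to C2 of the oxa-cage; alkene C12=C13)
Conditions: ZnCl2 (1.0 equiv), excess diene, CH2Cl2, sealed tube, 0 °C to rt
Reagents that add atoms: none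
Why: Lewis-acid-promoted Diels–Alder reaction of the doubly activated alkylidene β-keto lactone: suprafacial addition gives the cis ring fusion, and the diene should approach the alkene face that looks toward the flat C1 ketone, away from the bridgehead CH and its CH2O bridge, which sets C9 and the quaternary C8 relative to the cage.

Step 12
Reactants: 22 Diels–Alder adduct
Product: 23 1,2-diketone (8a-(2-oxopropanoyl) analogue of 22)
Conditions: p-TsOH·H2O (0.2 equiv), acetone/H2O 10:1, 50 °C; NaHCO3 quench
Reagents that add atoms: water, O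
Why: Acid-catalysed hydrolysis of the dimethyl ketal liberates the 1,2-diketone under conditions intended to be too mild to ionise the diketone toward the alkene; no stereocentre changes.

Step 13
Reactants: 23 1,2-diketone
Product: 24 11,12-didehydro target (bicyclo[3.2.1]octene ketol; alkene C11=C12)
Conditions: toluene (0.01 M), 2,6-di-tert-butyl-4-methylpyridine (0.1 equiv), 150 °C, sealed tube
Reagents that add atoms: none
Why: Concerted thermal carbonyl-ene reaction of the activated 1,2-diketone: the outer carbonyl carbon bonds to the nearer alkene carbon C13 (five-membered ring) while its oxygen takes the allylic hydrogen of C11 across the alkene, a geometry open only to the bicyclo[3.2.1] mode that places OH toward the three-carbon bridge and methyl exo at C16, while C13 is fixed by the tether from C8.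

Step 14
Reactants: 24 11,12-didehydro target
Product: 25 target CNP0538153.1
Conditions: H2 (1 atm), Pd/C (10 wt%), EtOAc, rt
Reagents that add atoms: none
Why: Heterogeneous hydrogenation of the disubstituted alkene creates no stereocentre and should leave ketones, lactone and tertiary alcohol untouched.

**Compound list**

1 | methyl 5-chloro-5-oxopentanoate | COC(=O)CCCC(Cl)=O | starting material
2 | (2-methylprop-1-en-1-yl)magnesium bromide | CC(C)=C[Mg]Br | starting material
3 | methyl 7-methyl-5-oxooct-6-enoate | COC(=O)CCCC(=O)C=C(C)C | intermediate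
4 | methyl (S)-5-hydroxy-7-methyloct-6-enoate | CC(C)=C[C@@H](O)CCCC(=O)OC | intermediate
5 | (S)-6-(2-methylprop-1-en-1-yl)tetrahydro-2H-pyran-2-one | CC(C)=C[C@@H]1CCCC(=O)O1 | intermediate
6 | (S)-trimethyl{[2-(2-methylprop-1-en-1-yl)-3,4-dihydro-2H-pyran-6-yl]oxy}silane | CC(C)=C[C@@H]1CCC=C(O[Si](C)(C)C)O1 | intermediate
7 | trimethylsilyl (R)-6,6-dimethylcyclohex-3-ene-1-carboxylate | CC1(C)C=CCC[C@H]1C(=O)O[Si](C)(C)C | intermediate
8 | (R)-(6,6-dimethylcyclohex-3-en-1-yl)methanol | CC1(C)C=CCC[C@H]1CO | intermediate
9 | (R)-tert-butyl[(6,6-dimethylcyclohex-3-en-1-yl)methoxy]dimethylsilane | CC1(C)C=CCC[C@H]1CO[Si](C)(C)C(C)(C)C | intermediate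
10 | (R)-5-{[(tert-butyldimethylsilyl)oxy]methyl}-4,4-dimethylcyclohex-2-en-1-one | CC1(C)C=CC(=O)C[C@H]1CO[Si](C)(C)C(C)(C)C | intermediate
11 | bromoethene (vinyl bromide) | C=CBr | starting material
12 | (5R,6R)-5-{[(tert-butyldimethylsilyl)oxy]methyl}-4,4-dimethyl-6-vinylcyclohex-2-en-1-one (vinyl trans to the silyloxymethyl arm) | CC1(C)C=CC(=O)[C@H](C=C)[C@H]1CO[Si](C)(C)C(C)(C)C | intermediate
13 | formaldehyde | C=O | starting material
14 | (5S,6S)-5-{[(tert-butyldimethylsilyl)oxy]methyl}-6-(hydroxymethyl)-4,4-dimethyl-6-vinylcyclohex-2-en-1-one (CH2OH trans to the silyloxymethyl arm) | CC1(C)C=CC(=O)[C@](C=C)(CO)[C@H]1CO[Si](C)(C)C(C)(C)C | intermediate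
15 | methyl 4,4-dimethoxy-3-oxopentanoate | COC(=O)CC(=O)C(C)(OC)OC | starting material
16 | [(1S,6S)-6-{[(tert-butyldimethylsilyl)oxy]methyl}-5,5-dimethyl-2-oxo-1-vinylcyclohex-3-en-1-yl]methyl 4,4-dimethoxy-3-oxopentanoate | CC1(C)C=CC(=O)[C@](C=C)(COC(=O)CC(=O)C(C)(OC)OC)[C@H]1CO[Si](C)(C)C(C)(C)C | intermediate
17 | [(1S,6S)-6-(hydroxymethyl)-5,5-dimethyl-2-oxo-1-vinylcyclohex-3-en-1-yl]methyl 4,4-dimethoxy-3-oxopentanoate | CC1(C)C=CC(=O)[C@](C=C)(COC(=O)CC(=O)C(C)(OC)OC)[C@H]1CO | intermediate
18 | [(1S,2S,5S)-8,8-dimethyl-3-oxo-2-vinyl-6-oxabicyclo[3.2.1]octan-2-yl]methyl 4,4-dimethoxy-3-oxopentanoate | CC1(C)[C@@H]2CC(=O)[C@](C=C)(COC(=O)CC(=O)C(C)(OC)OC)[C@H]1CO2 | intermediate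
19 | [(1S,2S,5S)-2-formyl-8,8-dimethyl-3-oxo-6-oxabicyclo[3.2.1]octan-2-yl]methyl 4,4-dimethoxy-3-oxopentanoate | CC1(C)[C@@H]2CC(=O)[C@](C=O)(COC(=O)CC(=O)C(C)(OC)OC)[C@H]1CO2 | intermediate
20 | spiro alkylidene lactone: 3-(2,2-dimethoxypropanoyl)-5,6-dihydro-2H-pyran-2-one spiro-fused at C5 to C2 of the (1S,5S)-8,8-dimethyl-6-oxabicyclo[3.2.1]octan-3-one cage | CC1(C)[C@@H]2CC(=O)[C@]3(COC(=O)C(C(=O)C(C)(OC)OC)=C3)[C@H]1CO2 | intermediate
21 | buta-1,3-diene | C=CC=C | starting material
22 | Diels–Alder adduct: cis-fused cyclohexene δ-lactone with the 2,2-dimethoxypropanoyl group on C8, spiro at C10 to the oxa-cage, C11 on the lactone face of the C1 ketone | CC1(C)[C@@H]2CC(=O)[C@]3(COC(=O)[C@@]4(C(=O)C(C)(OC)OC)CC=CC[C@H]43)[C@H]1CO2 | intermediate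
23 | 1,2-diketone: as 22 with a 2-oxopropanoyl group on C8 | CC1(C)[C@@H]2CC(=O)[C@]3(COC(=O)[C@@]4(C(=O)C(C)=O)CC=CC[C@H]43)[C@H]1CO2 | intermediate
24 | 11,12-didehydro target: bicyclo[3.2.1]oct-ene ketol with 16-OH toward the C11–C12 bridge and 16-methyl exo | CC1(C)[C@@H]2CC(=O)[C@]3(COC(=O)[C@@]45C[C@@H](C=C[C@H]43)[C@@](C)(O)C5=O)[C@H]1CO2 | intermediate
25 | CNP0538153.1 (3,6-epoxy-16-hydroxy-1,15-dioxo-6,7-seco-kauran-7,20-olide skeleton, configuration as in the SMILES) | CC1(C)[C@@H]2CC(=O)[C@]3(COC(=O)[C@@]45C[C@@H](CC[C@H]43)[C@@](C)(O)C5=O)[C@H]1CO2 | target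

**Totals.** Total step count: 14. Longest linear sequence: 14 steps (1 to 25).

**Steps most likely to fail**

1. Step 13 (ene closure of ring D). The cyclisation may take a stepwise, acid-type course or bond the diketone to the remote alkene carbon, which would give the bicyclo[2.2.2] skeleton; the diketone may also enolise and decompose before it cyclises. The fallback sets out from 23 and comes back at 25, replacing the pericyclic closure by a radical one and then correcting C16. SmI2/HMPA with t-BuOH in THF at −78 °C should reduce the 1,2-diketone to a ketyl that closes 5-exo onto the nearer alkene carbon (radical closure is kinetically biased to the five-membered ring). After reduction of the secondary radical this gives the saturated ketol, expected mainly with the oxygen exo, the 16-epimeric ketol F1. Burgess reagent should dehydrate it to the exocyclic enone F2, the only alkene the bridged skeleton allows. Ozonolysis (O3, then Me2S) gives the 15,16-dione F3. MeMgBr (1 equiv, THF, −78 °C) should add to the less hindered C16 carbonyl of the vicinal dione from the exo face (the side of the one-carbon bridge), giving 25 with methyl exo and OH toward the three-carbon bridge.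

2. Step 11 (Diels–Alder on the cage). Facial discrimination between the C1-ketone side and the bridgehead side of the spiro dienophile may be poor, so that the diene also adds from the wrong face. The fallback sets out from 16 and comes back at 22: the cycloaddition is done before the cage is closed, so that the bulky silyloxymethyl arm on C5 shields its face. OsO4/NaIO4/2,6-lutidine should cleave the vinyl group selectively over the electron-poor enone to the keto aldehyde F4. Piperidinium acetate closes the alkylidene lactone F5. Buta-1,3-diene with ZnCl2 should add anti to the silyloxymethyl arm to give the cis-fused adduct F6. HF·pyridine frees the hydroxy enone F7, and DBU closes the ether bridge by oxa-Michael addition to give 22.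

3. Step 6 (α'-vinylation). Over-vinylation, O-vinylation or isomerisation of the hindered enolate may erode the palladium-catalysed alkenylation. The fallback sets out from 10 and comes back at 14, building the same extended enolate by aldol chemistry. LDA and acetaldehyde at −78 °C give the aldol adduct F8 (diastereomer mixture). MsCl/Et3N gives the mesylate F9, and DBU eliminates to the (E)-ethylidene dienone F10. γ-Deprotonation with LDA/HMPA at −78 °C produces the same extended enolate as from 12, and formaldehyde gas then adds at the α-carbon, anti to the silyloxymethyl arm, to give 14.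

**Further compounds**

F1 | step 13 | 16-epimer of 25 (saturated ketol, 16-OH exo, 16-methyl toward the C11–C12 bridge) | CC1(C)[C@@H]2CC(=O)[C@]3(COC(=O)[C@@]45C[C@@H](CC[C@H]43)[C@](C)(O)C5=O)[C@H]1CO2
F2 | step 13 | 16-methylene-15-one (exocyclic enone of the bicyclo[3.2.1]octane) | CC1(C)[C@@H]2CC(=O)[C@]3(COC(=O)[C@@]45C[C@@H](CC[C@H]43)C(=C)C5=O)[C@H]1CO2
F3 | step 13 | 17-nor-15,16-dione | CC1(C)[C@@H]2CC(=O)[C@]3(COC(=O)[C@@]45C[C@@H](CC[C@H]43)C(=O)C5=O)[C@H]1CO2
F4 | step 11 | [(1S,6S)-6-{[(tert-butyldimethylsilyl)oxy]methyl}-1-formyl-5,5-dimethyl-2-oxocyclohex-3-en-1-yl]methyl 4,4-dimethoxy-3-oxopentanoate | CC1(C)C=CC(=O)[C@](C=O)(COC(=O)CC(=O)C(C)(OC)OC)[C@H]1CO[Si](C)(C)C(C)(C)C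
F5 | step 11 | monocyclic spiro alkylidene lactone (3-(2,2-dimethoxypropanoyl)-5,6-dihydro-2H-pyran-2-one spiro-fused at C5 to the silyloxymethyl cyclohexenone) | CC1(C)C=CC(=O)[C@]2(COC(=O)C(C(=O)C(C)(OC)OC)=C2)[C@H]1CO[Si](C)(C)C(C)(C)C
F6 | step 11 | Diels–Alder adduct of F5 (cis-fused cyclohexene lactone, silyl ether, ring-A enone intact) | CC1(C)C=CC(=O)[C@]2(COC(=O)[C@@]3(C(=O)C(C)(OC)OC)CC=CC[C@H]32)[C@H]1CO[Si](C)(C)C(C)(C)C
F7 | step 11 | desilylated hydroxy enone of F6 | CC1(C)C=CC(=O)[C@]2(COC(=O)[C@@]3(C(=O)C(C)(OC)OC)CC=CC[C@H]32)[C@H]1CO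
F8 | step 6 | (5R)-5-{[(tert-butyldimethylsilyl)oxy]methyl}-6-(1-hydroxyethyl)-4,4-dimethylcyclohex-2-en-1-one (diastereomer mixture) | CC1(C)C=CC(=O)C(C(C)O)[C@H]1CO[Si](C)(C)C(C)(C)C
F9 | step 6 | methanesulfonate of F8 | CC1(C)C=CC(=O)C(C(C)OS(C)(=O)=O)[C@H]1CO[Si](C)(C)C(C)(C)C
F10 | step 6 | (S,E)-5-{[(tert-butyldimethylsilyl)oxy]methyl}-6-ethylidene-4,4-dimethylcyclohex-2-en-1-one | CC1(C)C=CC(=O)/C(=C/C)[C@H]1CO[Si](C)(C)C(C)(C)C
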